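**Retrosynthetic overview**

- Rings A and B are bought as benzenes. Ring C is the only ring made, and it is closed through the O1–C8a bond by intramolecular SNAr of the C2 alkoxide of an enantiopure aldol (12) onto a C8a–F carbon.
- Enabling feature: in ring A, C8a is joined through C4a to the C4 ketone of ring C, so F–C8a=C4a–C4=O is a vinylogous acyl fluoride and the Meisenheimer charge rests on the C4 enolate. The C2–O1 bond is never broken, so C2 is carried with retention.
- Ring A comes from a C2v-symmetric linchpin, 2,4-dibromo-3-fluoro-1,5-bis(methoxymethoxy)benzene (3). One C–Br becomes the C4a–C4 acyl bond, the other marks C8 for a late Negishi coupling, and the fluorine between them is C8a, so a 6-substituted isomer cannot arise.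
- C2 is set by asymmetric transfer hydrogenation of a β-keto Weinreb amide. The side-chain centre comes from (+)-limonene oxide by ring cleavage, methylenation and a Barton iododecarboxylation that excises the one surplus carbon.
- End game: C8–CH2 Negishi coupling on the 8-bromoflavanone 14, then removal of three MOM groups.

Key step: step 7

Assumption: commercial (+)-limonene 1,2-oxide is the cis/trans mixture derived from (R)-limonene; the epoxide configuration is destroyed in step 8, so only its C4 (R) centre matters, and it maps onto the (R) side-chain centre of the target.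

**Step 1**
Reactants: 1 5-fluorobenzene-1,3-diol (5-fluororesorcinol)
Product: 2 1-fluoro-3,5-bis(methoxymethoxy)benzene
Conditions: MOMCl, i-Pr2NEt, CH2Cl2, 0 °C → rt
Reagents that add atoms: chloromethyl methyl ether (MOMCl), COCCl
Why: O-alkylation of both phenols gives base-stable acetals that tolerate the organolithium, amide-base and palladium steps and leave fluorine as the only nucleofuge on ring A.

**Step 2**
Reactants: 2 1-fluoro-3,5-bis(methoxymethoxy)benzene
Product: 3 2,4-dibromo-3-fluoro-1,5-bis(methoxymethoxy)benzene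
Conditions: NBS (2.1 equiv), MeCN, 0 °C → rt, dark
Reagents that add atoms: N-bromosuccinimide, O=C1CCC(=O)N1Br
Why: Electrophilic aromatic bromination, in which each bromine should enter para to one OMOM group and ortho to fluorine (the site between the two OMOM groups is the more hindered ortho,ortho position), so the symmetric dibromide with fluorine flanked by both handles is expected.

**Step 3**
Reactants: 4 methyl 4-hydroxybenzoate
Product: 5 methyl 4-(methoxymethoxy)benzoate
Conditions: MOMCl, i-Pr2NEt, CH2Cl2, 0 °C → rt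
Reagents that add atoms: chloromethyl methyl ether (MOMCl), COCCl
Why: O-alkylation masks the ring B phenol with the same acetal used on ring A, so that one operation removes all three at the end.

**Step 4**
Reactants: 5 methyl 4-(methoxymethoxy)benzoate; 6 N-methoxy-N-methylacetamide
Product: 8 N-methoxy-3-[4-(methoxymethoxy)phenyl]-N-methyl-3-oxopropanamide, via lithium amide enolate 7 (not isolated)
Conditions: 6, LiN(i-Pr)2 (2.2 equiv), THF, −78 °C; then 5, −78 → −20 °C; aq NH4Cl
Reagents that add atoms: none
Why: Crossed Claisen condensation of the amide enolate with a non-enolisable aryl ester, in which the β-keto amide is deprotonated as it forms, which drives the reaction and prevents a second addition.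

**Step 5**
Reactants: 8 N-methoxy-3-[4-(methoxymethoxy)phenyl]-N-methyl-3-oxopropanamide
Product: 9 (3S)-3-hydroxy-N-methoxy-3-[4-(methoxymethoxy)phenyl]-N-methylpropanamide
Conditions: RuCl[(S,S)-TsDPEN](p-cymene) (1 mol %), HCO2H/Et3N (5:2), DMF, 30 °C
Reagents that add atoms: none
Why: Noyori-type asymmetric transfer hydrogenation of an aryl ketone, in which the (S,S)-catalyst should deliver hydride to the face that gives the (S)-benzylic carbinol (the sense known for aryl alkyl ketones), which sets the future C2 of the flavanone.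

**Step 6**
Reactants: 3 2,4-dibromo-3-fluoro-1,5-bis(methoxymethoxy)benzene; 9 (3S)-3-hydroxy-N-methoxy-3-[4-(methoxymethoxy)phenyl]-N-methylpropanamide
Product: 12 (3S)-1-[3-bromo-2-fluoro-4,6-bis(methoxymethoxy)phenyl]-3-hydroxy-3-[4-(methoxymethoxy)phenyl]propan-1-one, via aryllithium 10 (not isolated), via chloromagnesium alkoxide 11 (not isolated)
Conditions: 3, n-BuLi (1.0 equiv), THF, −78 °C; add 11 [from 9, t-BuMgCl, THF, −40 °C]; −78 → −50 °C; aq NH4Cl
Reagents that add atoms: none
Why: Bromine–lithium exchange at one of two equivalent C–Br bonds followed by Weinreb ketone synthesis, in which the chelated tetrahedral intermediate should survive until the quench (so the aldol is never exposed to base), the low temperature keeps the ortho-fluoro aryllithium from losing LiF, and the carbinol centre is not touched.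

**Step 7**
Reactants: 12 (3S)-1-[3-bromo-2-fluoro-4,6-bis(methoxymethoxy)phenyl]-3-hydroxy-3-[4-(methoxymethoxy)phenyl]propan-1-one
Product: 14 (2S)-8-bromo-5,7-bis(methoxymethoxy)-2-[4-(methoxymethoxy)phenyl]-2,3-dihydro-4H-chromen-4-one, via potassium alkoxide 13 (not isolated)
Conditions: KN(SiMe3)2 (1.0 equiv), THF, −78 → −20 °C; AcOH, −78 °C
Reagents that add atoms: none
Why: KN(SiMe3)2 deprotonates the C2 carbinol and alkoxide 13 adds to C8a, the β-carbon of the vinylogous acyl fluoride F–C8a=C4a–C4=O, to give a Meisenheimer complex whose charge rests on the C4 enolate, and loss of fluoride restores ring A (intramolecular SNAr by addition–elimination). The closest known reaction type is the base-mediated cyclisation of aldols of 2-fluoroaryl ketones to chroman-4-ones and of 2-fluoroaryl 1,3-diketones to flavones. Ring C closes in a 6-endo-trig sense with respect to the C8a=C4a–C4=O unit and is the only ring formed. No stereocentre is created: the C2–O1 bond is never broken, so the (S) configuration from step 5 is carried into the flavanone with retention, which an oxa-Michael closure of a chalcone could not guarantee. The step needs cyclisation to outrun retro-aldol cleavage and E1cB dehydration of the aldolate; stoichiometric deprotonation at low temperature, the inductive pull of the ortho bromine on C8a and a cold acidic quench (so that no base remains to ring-open 14) are meant to secure this. Regiochemistry is fixed by the substrate, because fluorine is the only nucleofuge ortho to the ketone and the bromine next to it marks C8 for the side chain.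

**Step 8**
Reactants: 15 (+)-limonene 1,2-oxide [(4R)-1-methyl-4-(prop-1-en-2-yl)-7-oxabicyclo[4.1.0]heptane; cis/trans mixture]
Product: 17 (3R)-6-oxo-3-(prop-1-en-2-yl)heptanal, via limonene-1,2-diol 16 (not isolated)
Conditions: H5IO6, THF/H2O, 0 °C → rt
Reagents that add atoms: water, O
Why: Periodic acid opens the epoxide to the 1,2-diol and cleaves it (Malaprade-type glycol cleavage), so both epoxide diastereomers converge on one keto aldehyde while the C4 centre of the terpene is untouched.

**Step 9**
Reactants: 17 (3R)-6-oxo-3-(prop-1-en-2-yl)heptanal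
Product: 18 (3R)-6-oxo-3-(prop-1-en-2-yl)heptanoic acid
Conditions: NaClO2, NaH2PO4, 2-methyl-2-butene, t-BuOH/H2O, 0 °C → rt
Reagents that add atoms: sodium chlorite, [Na+].[O-]Cl=O
Why: Pinnick oxidation is selective for the aldehyde, and the excess 2-methyl-2-butene scavenges HOCl so that the isopropenyl group should be spared.

**Step 10**
Reactants: 18 (3R)-6-oxo-3-(prop-1-en-2-yl)heptanoic acid
Product: 19 (3R)-6-methyl-3-(prop-1-en-2-yl)hept-6-enoic acid
Conditions: Ph3PCH3Br, KOt-Bu (2.5 equiv each), THF, 0 °C → rt; then aq HCl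
Reagents that add atoms: methylenetriphenylphosphorane (from methyltriphenylphosphonium bromide and KOt-Bu), C=P(c1ccccc1)(c1ccccc1)c1ccccc1
Why: Wittig methylenation of the methyl ketone in the presence of the carboxylate (one extra equivalent of base), with the stereocentre β to the carboxylate and therefore not enolisable.

**Step 11**
Reactants: 19 (3R)-6-methyl-3-(prop-1-en-2-yl)hept-6-enoic acid
Product: 21 (3S)-3-(iodomethyl)-2,6-dimethylhepta-1,6-diene, via Barton ester 20 (not isolated)
Conditions: 1-hydroxypyridine-2(1H)-thione, DCC, CH2Cl2, 0 °C → rt, dark; then CHI3, hv (W lamp), rt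
Reagents that add atoms: iodoform, IC(I)I
Why: Barton decarboxylative iodination, in which the thiohydroxamate ester fragments to the primary alkyl radical that should abstract iodine from CHI3 faster than it can cyclise onto the 1,1-disubstituted alkene; the carbon lost as CO2 is the surplus carbon of the terpene skeleton and the stereocentre is not involved (the descriptor changes only by priority).

**Step 12**
Reactants: 21 (3S)-3-(iodomethyl)-2,6-dimethylhepta-1,6-diene; 14 (2S)-8-bromo-5,7-bis(methoxymethoxy)-2-[4-(methoxymethoxy)phenyl]-2,3-dihydro-4H-chromen-4-one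
Product: 23 (2S)-5,7-bis(methoxymethoxy)-2-[4-(methoxymethoxy)phenyl]-8-[(2R)-5-methyl-2-(prop-1-en-2-yl)hex-5-en-1-yl]-2,3-dihydro-4H-chromen-4-one, via alkylzinc iodide 22 (not isolated)
Conditions: 21, Zn dust (activated), LiCl, THF, 40 °C; then 14, Pd(OAc)2 (5 mol %), SPhos (10 mol %), THF, 60 °C
Reagents that add atoms: none
Why: Zinc insertion followed by Negishi sp3–sp2 coupling, in which SPhos-ligated zerovalent palladium should insert into the hindered, electron-rich C8–Br bond and reductively eliminate faster than β-hydride elimination; no base is present, so C2 of the flavanone and the β-centre of the alkyl group are retained.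

**Step 13**
Reactants: 23 (2S)-5,7-bis(methoxymethoxy)-2-[4-(methoxymethoxy)phenyl]-8-[(2R)-5-methyl-2-(prop-1-en-2-yl)hex-5-en-1-yl]-2,3-dihydro-4H-chromen-4-one
Product: 24 remangiflavanone A [(2S)-5,7-dihydroxy-2-(4-hydroxyphenyl)-8-[(2R)-5-methyl-2-(prop-1-en-2-yl)hex-5-en-1-yl]-2,3-dihydro-4H-chromen-4-one]
Conditions: 3 M aq HCl/MeOH (1:5), 40 °C
Reagents that add atoms: none
Why: Acid-catalysed acetal exchange (transacetalisation to dimethoxymethane) removes the three MOM groups under conditions that should leave the flavanone C2 configuration intact and be too weakly acidic to protonate the 1,1-disubstituted alkenes.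

**Compound list**

1 | 5-fluorobenzene-1,3-diol (5-fluororesorcinol) | Oc1cc(O)cc(F)c1 | starting material
2 | 1-fluoro-3,5-bis(methoxymethoxy)benzene | COCOc1cc(F)cc(OCOC)c1 | intermediate
3 | 2,4-dibromo-3-fluoro-1,5-bis(methoxymethoxy)benzene | COCOc1cc(OCOC)c(Br)c(F)c1Br | intermediate
4 | methyl 4-hydroxybenzoate | COC(=O)c1ccc(O)cc1 | starting material
5 | methyl 4-(methoxymethoxy)benzoate | COCOc1ccc(cc1)C(=O)OC | intermediate
6 | N-methoxy-N-methylacetamide | CON(C)C(C)=O | starting material
7 | lithium enolate of N-methoxy-N-methylacetamide | C=C(O[Li])N(C)OC | intermediate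
8 | N-methoxy-3-[4-(methoxymethoxy)phenyl]-N-methyl-3-oxopropanamide | CON(C)C(=O)CC(=O)c1ccc(OCOC)cc1 | intermediate
9 | (3S)-3-hydroxy-N-methoxy-3-[4-(methoxymethoxy)phenyl]-N-methylpropanamide | CON(C)C(=O)C[C@H](O)c1ccc(OCOC)cc1 | intermediate
10 | [3-bromo-2-fluoro-4,6-bis(methoxymethoxy)phenyl]lithium | [Li]c1c(F)c(Br)c(OCOC)cc1OCOC | intermediate
11 | chloromagnesium alkoxide of 9 | CON(C)C(=O)C[C@H](O[Mg]Cl)c1ccc(OCOC)cc1 | intermediate
12 | (3S)-1-[3-bromo-2-fluoro-4,6-bis(methoxymethoxy)phenyl]-3-hydroxy-3-[4-(methoxymethoxy)phenyl]propan-1-one | O=C(C[C@H](O)c1ccc(OCOC)cc1)c1c(F)c(Br)c(OCOC)cc1OCOC | intermediate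
13 | potassium alkoxide of 12 | O=C(C[C@H]([O-])c1ccc(OCOC)cc1)c1c(F)c(Br)c(OCOC)cc1OCOC.[K+] | intermediate
14 | (2S)-8-bromo-5,7-bis(methoxymethoxy)-2-[4-(methoxymethoxy)phenyl]-2,3-dihydro-4H-chromen-4-one | COCOc1cc(OCOC)c2c(c1Br)O[C@H](c1ccc(OCOC)cc1)CC2=O | intermediate
15 | (+)-limonene 1,2-oxide, (4R)-1-methyl-4-(prop-1-en-2-yl)-7-oxabicyclo[4.1.0]heptane, cis/trans mixture | CC12CC[C@H](CC1O2)C(=C)C | starting material
16 | (4R)-1-methyl-4-(prop-1-en-2-yl)cyclohexane-1,2-diol | CC1(O)CC[C@H](CC1O)C(=C)C | intermediate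
17 | (3R)-6-oxo-3-(prop-1-en-2-yl)heptanal | CC(=O)CC[C@H](CC=O)C(=C)C | intermediate
18 | (3R)-6-oxo-3-(prop-1-en-2-yl)heptanoic acid | CC(=O)CC[C@H](CC(=O)O)C(=C)C | intermediate
19 | (3R)-6-methyl-3-(prop-1-en-2-yl)hept-6-enoic acid | C=C(C)CC[C@H](CC(=O)O)C(=C)C | intermediate
20 | 2-thioxopyridin-1(2H)-yl (3R)-6-methyl-3-(prop-1-en-2-yl)hept-6-enoate (Barton ester) | C=C(C)CC[C@H](CC(=O)ON1C=CC=CC1=S)C(=C)C | intermediate
21 | (3S)-3-(iodomethyl)-2,6-dimethylhepta-1,6-diene | C=C(C)CC[C@H](CI)C(=C)C | intermediate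
22 | [(2S)-5-methyl-2-(prop-1-en-2-yl)hex-5-en-1-yl]zinc iodide | C=C(C)CC[C@H](C[Zn]I)C(=C)C | intermediate
23 | (2S)-5,7-bis(methoxymethoxy)-2-[4-(methoxymethoxy)phenyl]-8-[(2R)-5-methyl-2-(prop-1-en-2-yl)hex-5-en-1-yl]-2,3-dihydro-4H-chromen-4-one | C=C(C)CC[C@H](Cc1c(OCOC)cc(OCOC)c2c1O[C@H](c1ccc(OCOC)cc1)CC2=O)C(=C)C | intermediate
24 | remangiflavanone A | C=C(C)CC[C@H](Cc1c(O)cc(O)c2c1O[C@H](c1ccc(O)cc1)CC2=O)C(=C)C | target

**Step count and risks**

Total steps: 13. Longest linear sequence: 7 steps (steps 3, 4, 5, 6, 7, 12, 13).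

The three steps most likely to fail:

1. Step 7. Retro-aldol cleavage and re-addition of the aldolate (erosion of C2 purity) or E1cB dehydration to the chalcone may outrun the SNAr closure. Fallback, setting out from 12 and returning at 14:
   - Dess–Martin oxidation of 12 would give 1-[3-bromo-2-fluoro-4,6-bis(methoxymethoxy)phenyl]-3-[4-(methoxymethoxy)phenyl]propane-1,3-dione F1.
   - K2CO3 in DMF should close the same O1–C8a bond through the enol oxygen, where no aldolate exists, to give 8-bromo-5,7-bis(methoxymethoxy)-2-[4-(methoxymethoxy)phenyl]-4H-chromen-4-one F2.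
   - Enantioselective hydrogenation of the C2=C3 bond of F2 with a chiral ruthenium N-heterocyclic carbene catalyst (from [Ru(cod)(2-methylallyl)2], a chiral imidazolinium salt and KOt-Bu, under H2), a known reaction of flavones, should give (2S)-8-bromo-5,7-bis(methoxymethoxy)-2-[4-(methoxymethoxy)phenyl]-3,4-dihydro-2H-chromen-4-ol F3; the C4 configuration is immaterial.
   - Dess–Martin re-oxidation of F3 returns to 14.

2. Step 12. Oxidative addition into the hindered, electron-rich C8–Br bond may be slow, and β-hydride elimination from the alkylpalladium intermediate (its β-hydrogen is allylic) may lead to protodebromination or a rearranged chain. Fallback, setting out from 3 and returning at 23: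
   - Bromine–magnesium exchange of 3 (i-PrMgCl·LiCl, THF) and Li2CuCl4-catalysed Kumada-type alkylation with iodide 21 would give 2-bromo-3-fluoro-1,5-bis(methoxymethoxy)-4-[(2R)-5-methyl-2-(prop-1-en-2-yl)hex-5-en-1-yl]benzene F4.
   - Bromine–lithium exchange of F4 (n-BuLi, −78 °C) and acylation with 11 as in step 6 would give (3S)-1-{2-fluoro-4,6-bis(methoxymethoxy)-3-[(2R)-5-methyl-2-(prop-1-en-2-yl)hex-5-en-1-yl]phenyl}-3-hydroxy-3-[4-(methoxymethoxy)phenyl]propan-1-one F5.
   - The SNAr closure of step 7 applied to F5 leads to 23.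

3. Step 13. While the last MOM group is being cleaved, the acid may protonate the isopropenyl group and let the C7 hydroxyl (or methanol) add to it, closing a chroman ring or adding solvent. Fallback, setting out from 14 and returning at 24:
   - Before any alkene is present, 3 M HCl/MeOH on 14 would give (2S)-8-bromo-5,7-dihydroxy-2-(4-hydroxyphenyl)-2,3-dihydro-4H-chromen-4-one F6.
   - TBSOTf and 2,6-lutidine would give (2S)-8-bromo-5,7-bis[(tert-butyldimethylsilyl)oxy]-2-{4-[(tert-butyldimethylsilyl)oxy]phenyl}-2,3-dihydro-4H-chromen-4-one F7.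
   - Negishi coupling of F7 with 22 as in step 12 would give (2S)-5,7-bis[(tert-butyldimethylsilyl)oxy]-2-{4-[(tert-butyldimethylsilyl)oxy]phenyl}-8-[(2R)-5-methyl-2-(prop-1-en-2-yl)hex-5-en-1-yl]-2,3-dihydro-4H-chromen-4-one F8.
   - HF·pyridine in THF/pyridine at 0 °C then gives 24 without strong protic acid.

**Further compounds**

F1 | step 7 | 1-[3-bromo-2-fluoro-4,6-bis(methoxymethoxy)phenyl]-3-[4-(methoxymethoxy)phenyl]propane-1,3-dione | O=C(CC(=O)c1ccc(OCOC)cc1)c1c(F)c(Br)c(OCOC)cc1OCOC
F2 | step 7 | 8-bromo-5,7-bis(methoxymethoxy)-2-[4-(methoxymethoxy)phenyl]-4H-chromen-4-one | O=c1cc(-c2ccc(OCOC)cc2)oc2c(Br)c(OCOC)cc(OCOC)c12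
F3 | step 7 | (2S)-8-bromo-5,7-bis(methoxymethoxy)-2-[4-(methoxymethoxy)phenyl]-3,4-dihydro-2H-chromen-4-ol | COCOc1cc(OCOC)c2c(c1Br)O[C@H](c1ccc(OCOC)cc1)CC2O
F4 | step 12 | 2-bromo-3-fluoro-1,5-bis(methoxymethoxy)-4-[(2R)-5-methyl-2-(prop-1-en-2-yl)hex-5-en-1-yl]benzene | C=C(C)CC[C@H](Cc1c(F)c(Br)c(OCOC)cc1OCOC)C(=C)C
F5 | step 12 | (3S)-1-{2-fluoro-4,6-bis(methoxymethoxy)-3-[(2R)-5-methyl-2-(prop-1-en-2-yl)hex-5-en-1-yl]phenyl}-3-hydroxy-3-[4-(methoxymethoxy)phenyl]propan-1-one | C=C(C)CC[C@H](Cc1c(OCOC)cc(OCOC)c(C(=O)C[C@H](O)c2ccc(OCOC)cc2)c1F)C(=C)C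
F6 | step 13 | (2S)-8-bromo-5,7-dihydroxy-2-(4-hydroxyphenyl)-2,3-dihydro-4H-chromen-4-one | Oc1cc(O)c2c(c1Br)O[C@H](c1ccc(O)cc1)CC2=O
F7 | step 13 | (2S)-8-bromo-5,7-bis[(tert-butyldimethylsilyl)oxy]-2-{4-[(tert-butyldimethylsilyl)oxy]phenyl}-2,3-dihydro-4H-chromen-4-one | CC(C)(C)[Si](C)(C)Oc1cc(O[Si](C)(C)C(C)(C)C)c2c(c1Br)O[C@H](c1ccc(O[Si](C)(C)C(C)(C)C)cc1)CC2=O
F8 | step 13 | (2S)-5,7-bis[(tert-butyldimethylsilyl)oxy]-2-{4-[(tert-butyldimethylsilyl)oxy]phenyl}-8-[(2R)-5-methyl-2-(prop-1-en-2-yl)hex-5-en-1-yl]-2,3-dihydro-4H-chromen-4-one | C=C(C)CC[C@H](Cc1c(O[Si](C)(C)C(C)(C)C)cc(O[Si](C)(C)C(C)(C)C)c2c1O[C@H](c1ccc(O[Si](C)(C)C(C)(C)C)cc1)CC2=O)C(=C)C
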